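**Plan**

Rings are named A (benzo), C (pyranone), B (aryl) for the unprimed flavanone and D (benzo), F (pyranone), E (syringyl) for the doubly primed one.

1. Retrosynthesis: benzylate the three phenols, then remove H2 across C2–C3 and C2''–C3'' to reach a 2'–8''-linked biflavone with no stereocentre.
2. Cut O1–C8a and O1''–C8a'' to a bis(1,3-diketone) with fluorine on C8a and C8a''. The enabling feature: ring D has two oxygens ortho to the acyl-bearing C4a'' (at C5'' and C8a''), and only the one at C8a'', beside the C2'–C8'' biaryl bond, may become O1''; a fluorine there marks the carbon that receives the ring oxygen.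
3. Cut the diketones at C2–C3 and C2''–C3'' (Claisen) and the biaryl at C2'–C8'' (Suzuki–Miyaura). This gives ring A and ring D fluoroacetophenones from 1-fluoro-3,5-dimethoxybenzene, a ring B bromo ester from isovanillin, and benzylated methyl syringate.
4. Forward: biaryl first, then C2''–C3'', then C2–C3; rings C and F close together in one operation; reduction and deprotection follow.
5. Stereochemistry: C2 and C2'' (both S) are set together by catalyst-controlled enantioselective hydrogenation of the two C2=C3 bonds with a chiral ruthenium N-heterocyclic carbene catalyst; the C4 carbinols formed on the way are oxidised back.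

Key step: step 13

Assumption 1: the target defines only C2 and C2''; the C2'–C8'' axis has four ortho substituents and is left undefined, so the route does not control it, and any atropodiastereomers of 20 would be separated or thermally equilibrated at the end.

Assumption 2: the (R,R) carbene precursor is written for step 14; the ligand antipode that gives the 2S series would first be fixed on a model 5,7-dialkoxyflavone, and the (S,S) salt used if the model reduces to 2R.

**Route**

Step 1
Reactants: 1 1-fluoro-3,5-dimethoxybenzene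
Product: 2 1-(2-fluoro-4,6-dimethoxyphenyl)ethan-1-one
Conditions: AcCl, AlCl3, CH2Cl2, −10 → 0 °C
Reagents that add atoms: acetyl chloride, CC(=O)Cl
Why: Friedel–Crafts acylation should go to C2 of 1, which is para to one methoxy group, ortho to the other and flanked by the small fluorine, in preference to C4 between the two methoxy groups, as is usual for resorcinol dimethyl ethers; low temperature keeps AlCl3 from cleaving the new ortho methoxy group.

Step 2
Reactants: 2 1-(2-fluoro-4,6-dimethoxyphenyl)ethan-1-one
Product: 3 1-(2-fluoro-6-hydroxy-4-methoxyphenyl)ethan-1-one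
Conditions: BCl3, CH2Cl2, −78 → 0 °C; then H2O
Reagents that add atoms: none
Why: Chelation-directed Lewis-acid ether cleavage: BCl3 bound to the ketone oxygen reaches only the ortho methoxy group through a six-membered chelate, so the para methoxy group and the C–F bond should stay intact.

Step 3
Reactants: 3 1-(2-fluoro-6-hydroxy-4-methoxyphenyl)ethan-1-one
Product: 4 1-[2-(benzyloxy)-6-fluoro-4-methoxyphenyl]ethan-1-one (ring A ketone)
Conditions: BnBr, K2CO3, DMF, 50 °C
Reagents that add atoms: benzyl bromide, BrCc1ccccc1
Why: Williamson ether synthesis on the phenoxide; benzyl is chosen because a free or anionic oxygen ortho to the acyl group would shut down the later fluoride displacement and because it leaves by hydrogenolysis at the very end.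

Step 4
Reactants: 4 1-[2-(benzyloxy)-6-fluoro-4-methoxyphenyl]ethan-1-one
Product: 5 1-[6-(benzyloxy)-3-bromo-2-fluoro-4-methoxyphenyl]ethan-1-one (ring D bromoketone)
Conditions: NBS, MeCN, 0 °C → rt, dark
Reagents that add atoms: N-bromosuccinimide, O=C1CCC(=O)N1Br
Why: Electrophilic aromatic bromination should take place at C3, para to the benzyloxy group and between fluorine and methoxy, since the only other free position lies between two alkoxy groups; polar, acid-free conditions disfavour bromination of the acetyl methyl group.

Step 5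
Reactants: 6 isovanillin (3-hydroxy-4-methoxybenzaldehyde)
Product: 7 2-bromo-3-hydroxy-4-methoxybenzaldehyde
Conditions: Br2, NaOAc, Fe powder (cat.), AcOH, rt
Reagents that add atoms: bromine, BrBr
Why: Electrophilic aromatic bromination ortho to the free phenol; the buffered Br2/Fe procedure is the standard entry to 2-bromoisovanillin, the position between hydroxyl and formyl being the one attacked.

Step 6
Reactants: 7 2-bromo-3-hydroxy-4-methoxybenzaldehyde
Product: 8 2-bromo-3,4-dimethoxybenzaldehyde
Conditions: MeI, K2CO3, DMF, rt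
Reagents that add atoms: iodomethane, CI
Why: Williamson ether synthesis (O-methylation of the phenoxide).

Step 7
Reactants: 8 2-bromo-3,4-dimethoxybenzaldehyde
Product: 9 methyl 2-bromo-3,4-dimethoxybenzoate
Conditions: I2, KOH, MeOH, 0 °C
Reagents that add atoms: methanol, CO
Why: Oxidative esterification: the methyl hemiacetal of the aldehyde is oxidised by hypoiodite formed from I2 and KOH, which gives the methyl ester in one operation without touching the aryl bromide.

Step 8
Reactants: 9 methyl 2-bromo-3,4-dimethoxybenzoate
Product: 10 methyl 3,4-dimethoxy-2-(4,4,5,5-tetramethyl-1,3,2-dioxaborolan-2-yl)benzoate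
Conditions: B2pin2, PdCl2(dppf) (5 mol %), KOAc, 1,4-dioxane, 90 °C
Reagents that add atoms: bis(pinacolato)diboron, CC1(C)OB(OC1(C)C)B1OC(C)(C)C(C)(C)O1
Why: Miyaura borylation; the ester-activated C–Br bond should undergo oxidative addition readily, and KOAc is too weak a base to trigger Suzuki homocoupling.

Step 9
Reactants: 5 1-[6-(benzyloxy)-3-bromo-2-fluoro-4-methoxyphenyl]ethan-1-one, 10 methyl 3,4-dimethoxy-2-(4,4,5,5-tetramethyl-1,3,2-dioxaborolan-2-yl)benzoate
Product: 11 methyl 2-[3-acetyl-4-(benzyloxy)-2-fluoro-6-methoxyphenyl]-3,4-dimethoxybenzoate (biaryl keto ester)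
Conditions: Pd(OAc)2 (5 mol %), SPhos (10 mol %), K3PO4, toluene/H2O (10:1), 100 °C
Reagents that add atoms: none
Why: Suzuki–Miyaura coupling with an SPhos-ligated palladium catalyst, a system suited to biaryls with four ortho substituents; boron sits on the ester ring because an ortho-ester boronate resists protodeboronation, whereas a boronate flanked by fluorine and alkoxy would not.

Step 10
Reactants: 12 methyl syringate (methyl 4-hydroxy-3,5-dimethoxybenzoate)
Product: 13 methyl 4-(benzyloxy)-3,5-dimethoxybenzoate
Conditions: BnBr, K2CO3, DMF, 60 °C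
Reagents that add atoms: benzyl bromide, BrCc1ccccc1
Why: Williamson ether synthesis.

Step 11
Reactants: 11 methyl 2-[3-acetyl-4-(benzyloxy)-2-fluoro-6-methoxyphenyl]-3,4-dimethoxybenzoate, 13 methyl 4-(benzyloxy)-3,5-dimethoxybenzoate
Product: 14 methyl 2-[4-(benzyloxy)-3-{3-[4-(benzyloxy)-3,5-dimethoxyphenyl]-3-oxopropanoyl}-2-fluoro-6-methoxyphenyl]-3,4-dimethoxybenzoate (diketone ester)
Conditions: LiN(SiMe3)2 (3 equiv), 13 (2.5 equiv), THF, −78 °C → rt; aq. HCl
Reagents that add atoms: none
Why: Crossed Claisen condensation: the methyl ketone of 11 is the only enolisable position, its lithium enolate should acylate on the unhindered ester 13 used in excess and not on the ring B ester, which is shielded by the orthogonal ring D and deactivated by its para methoxy group, and deprotonation of the product diketone drives the reaction.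

Step 12
Reactants: 14 diketone ester, 4 1-[2-(benzyloxy)-6-fluoro-4-methoxyphenyl]ethan-1-one
Product: 15 1-[2-(benzyloxy)-6-fluoro-4-methoxyphenyl]-3-{2-[4-(benzyloxy)-3-{3-[4-(benzyloxy)-3,5-dimethoxyphenyl]-3-oxopropanoyl}-2-fluoro-6-methoxyphenyl]-3,4-dimethoxyphenyl}propane-1,3-dione (difluoro bis(1,3-diketone))
Conditions: 4 (3 equiv), LiN(SiMe3)2 (4.5 equiv), THF, −78 °C; then 14, −78 → 45 °C; aq. HCl
Reagents that add atoms: none
Why: Crossed Claisen condensation: the diketone of 14 is first masked as its lithium enolate, so the only electrophile left is the ring B methyl ester, which should be taken by the excess lithium enolate of 4 on warming, the new diketone again being trapped as its enolate.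

Step 13
Reactants: 15 difluoro bis(1,3-diketone)
Product: 17 5-(benzyloxy)-8-{6-[5-(benzyloxy)-7-methoxy-4-oxo-4H-chromen-2-yl]-2,3-dimethoxyphenyl}-2-[4-(benzyloxy)-3,5-dimethoxyphenyl]-7-methoxy-4H-chromen-4-one (tribenzyl biflavone), via ring A/C-closed fluoro diketone 16 (not isolated)
Conditions: K2CO3 (4 equiv), dry DMF, 100 °C
Reagents that add atoms: none
Why: K2CO3 deprotonates each 1,3-diketone and the enolate oxygen on the carbon that becomes C2 (or C2'') adds to the fluorine-bearing carbon C8a (or C8a''), giving a Meisenheimer-type anion that is stabilised by the ortho acyl carbon C4 (or C4'') and then loses fluoride. The closest known reaction type is the SNAr cyclisation of 1-(2-fluoroaryl)-1,3-diketones to chromones and flavones. Ring C (O1–C8a) and ring F (O1''–C8a'') each close as a six-membered intramolecular addition–elimination, 6-endo with respect to the C4a=C8a bond of the vinylogous acyl fluoride, the carbonyl oxygen next to the fluoroarene being unable to reach the ipso carbon. No stereocentre is formed, the products being planar flavones. The selectivity required is regiochemical, ring D having to close on C8a'' beside the C2'–C8'' bond and not on the C5'' oxygen, and it is secured because only C8a'' bears a leaving group while O5'' is capped as a benzyl ether; on both benzo rings the alkoxy groups are meta to fluorine and so do not feed electron density to the attacked carbon. The less hindered ring A should close first (16), and the slower closure next to the biaryl axis can be forced by heat because all species are robust aromatics.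

Step 14
Reactants: 17 tribenzyl biflavone
Product: 19 (2S,4S)-5-(benzyloxy)-8-{6-[(2S,4S)-5-(benzyloxy)-4-hydroxy-7-methoxy-3,4-dihydro-2H-chromen-2-yl]-2,3-dimethoxyphenyl}-2-[4-(benzyloxy)-3,5-dimethoxyphenyl]-7-methoxy-3,4-dihydro-2H-chromen-4-ol (tribenzyl bis-cis-flavan-4-ol), via tribenzyl biflavanone 18 (not isolated)
Conditions: Ru(cod)(2-methylallyl)2 (10 mol %), (R,R)-SINpEt·HBF4 [1,3-bis((R)-1-(naphthalen-1-yl)ethyl)-4,5-dihydroimidazolium tetrafluoroborate, 20 mol %], KOt-Bu, H2 (100 bar), toluene/n-hexane, 40 °C
Reagents that add atoms: none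
Why: Enantioselective hydrogenation of flavones with a chiral ruthenium–NHC catalyst is an established reaction type: hydrogen is delivered to one face of each C2=C3 bond under catalyst control, which sets C2 and C2'' (both S) independently of each other and of the biaryl axis, while the accompanying carbonyl reduction, run on so that one oxidation level is carried forward, should give the cis carbinols whose C4 centres are removed in step 15.

Step 15
Reactants: 19 tribenzyl bis-cis-flavan-4-ol (with any residual ketone-level material)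
Product: 18 (2S)-5-(benzyloxy)-8-{6-[(2S)-5-(benzyloxy)-7-methoxy-4-oxo-3,4-dihydro-2H-chromen-2-yl]-2,3-dimethoxyphenyl}-2-[4-(benzyloxy)-3,5-dimethoxyphenyl]-7-methoxy-2,3-dihydro-4H-chromen-4-one (tribenzyl biflavanone)
Conditions: Dess–Martin periodinane (3 equiv), CH2Cl2, 0 °C → rt
Reagents that add atoms: none
Why: Dess–Martin oxidation of the two secondary benzylic carbinols back to ketones; the medium is neutral to weakly acidic, so C2 and C2'' should not epimerise by ring opening to the chalcone.

Step 16
Reactants: 18 tribenzyl biflavanone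
Product: 20 (2S)-5-hydroxy-8-{6-[(2S)-5-hydroxy-7-methoxy-4-oxo-3,4-dihydro-2H-chromen-2-yl]-2,3-dimethoxyphenyl}-2-(4-hydroxy-3,5-dimethoxyphenyl)-7-methoxy-2,3-dihydro-4H-chromen-4-one (CNP0229789.1)
Conditions: H2 (1 atm), Pd/C (10 wt %), EtOAc/THF, rt
Reagents that add atoms: none
Why: Hydrogenolysis of the three aryl benzyl ethers over Pd/C at ambient pressure in a neutral aprotic medium, conditions under which flavanone carbonyls, the benzylic C2–O1 bonds and the C2 stereocentres are normally retained.

**Compound list**

1 | 1-fluoro-3,5-dimethoxybenzene | COc1cc(F)cc(OC)c1 | starting material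
2 | 1-(2-fluoro-4,6-dimethoxyphenyl)ethan-1-one | CC(=O)c1c(F)cc(OC)cc1OC | intermediate
3 | 1-(2-fluoro-6-hydroxy-4-methoxyphenyl)ethan-1-one | CC(=O)c1c(O)cc(OC)cc1F | intermediate
4 | 1-[2-(benzyloxy)-6-fluoro-4-methoxyphenyl]ethan-1-one | CC(=O)c1c(F)cc(OC)cc1OCc1ccccc1 | intermediate
5 | 1-[6-(benzyloxy)-3-bromo-2-fluoro-4-methoxyphenyl]ethan-1-one | CC(=O)c1c(F)c(Br)c(OC)cc1OCc1ccccc1 | intermediate
6 | isovanillin | COc1ccc(C=O)cc1O | starting material
7 | 2-bromo-3-hydroxy-4-methoxybenzaldehyde | COc1ccc(C=O)c(Br)c1O | intermediate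
8 | 2-bromo-3,4-dimethoxybenzaldehyde | COc1ccc(C=O)c(Br)c1OC | intermediate
9 | methyl 2-bromo-3,4-dimethoxybenzoate | COC(=O)c1ccc(OC)c(OC)c1Br | intermediate
10 | methyl 3,4-dimethoxy-2-(4,4,5,5-tetramethyl-1,3,2-dioxaborolan-2-yl)benzoate | COC(=O)c1ccc(OC)c(OC)c1B1OC(C)(C)C(C)(C)O1 | intermediate
11 | methyl 2-[3-acetyl-4-(benzyloxy)-2-fluoro-6-methoxyphenyl]-3,4-dimethoxybenzoate | COC(=O)c1ccc(OC)c(OC)c1-c1c(OC)cc(OCc2ccccc2)c(C(C)=O)c1F | intermediate
12 | methyl syringate | COC(=O)c1cc(OC)c(O)c(OC)c1 | starting material
13 | methyl 4-(benzyloxy)-3,5-dimethoxybenzoate | COC(=O)c1cc(OC)c(OCc2ccccc2)c(OC)c1 | intermediate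
14 | methyl 2-[4-(benzyloxy)-3-{3-[4-(benzyloxy)-3,5-dimethoxyphenyl]-3-oxopropanoyl}-2-fluoro-6-methoxyphenyl]-3,4-dimethoxybenzoate | COC(=O)c1ccc(OC)c(OC)c1-c1c(OC)cc(OCc2ccccc2)c(C(=O)CC(=O)c2cc(OC)c(OCc3ccccc3)c(OC)c2)c1F | intermediate
15 | difluoro bis(1,3-diketone), tribenzyl protected | COc1cc(F)c(C(=O)CC(=O)c2ccc(OC)c(OC)c2-c2c(OC)cc(OCc3ccccc3)c(C(=O)CC(=O)c3cc(OC)c(OCc4ccccc4)c(OC)c3)c2F)c(OCc2ccccc2)c1 | intermediate
16 | 5-(benzyloxy)-2-{2-[4-(benzyloxy)-3-{3-[4-(benzyloxy)-3,5-dimethoxyphenyl]-3-oxopropanoyl}-2-fluoro-6-methoxyphenyl]-3,4-dimethoxyphenyl}-7-methoxy-4H-chromen-4-one | COc1cc(OCc2ccccc2)c2c(c1)oc(-c1ccc(OC)c(OC)c1-c1c(OC)cc(OCc3ccccc3)c(C(=O)CC(=O)c3cc(OC)c(OCc4ccccc4)c(OC)c3)c1F)cc2=O | intermediate (not isolated)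
17 | tribenzyl biflavone | COc1cc(OCc2ccccc2)c2c(c1)oc(-c1ccc(OC)c(OC)c1-c1c(OC)cc(OCc3ccccc3)c3c1oc(-c1cc(OC)c(OCc4ccccc4)c(OC)c1)cc3=O)cc2=O | intermediate
18 | (2S,2''S)-tribenzyl biflavanone | COc1cc(OCc2ccccc2)c2c(c1)O[C@H](c1ccc(OC)c(OC)c1-c1c(OC)cc(OCc3ccccc3)c3c1O[C@H](c1cc(OC)c(OCc4ccccc4)c(OC)c1)CC3=O)CC2=O | intermediate
19 | (2S,4S,2''S,4''S)-tribenzyl bis-cis-flavan-4-ol | COc1cc(OCc2ccccc2)c2c(c1)O[C@H](c1ccc(OC)c(OC)c1-c1c(OC)cc(OCc3ccccc3)c3c1O[C@H](c1cc(OC)c(OCc4ccccc4)c(OC)c1)C[C@@H]3O)C[C@@H]2O | intermediate
20 | CNP0229789.1, (2S,2''S)-biflavanone | COc1cc(O)c2c(c1)O[C@H](c1ccc(OC)c(OC)c1-c1c(OC)cc(O)c3c1O[C@H](c1cc(OC)c(O)c(OC)c1)CC3=O)CC2=O | target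

**Step count**

Total step count: 16. Longest linear sequence: 11 steps (steps 1, 2, 3, 4, 9, 11, 12, 13, 14, 15, 16 from 1; the branch from 6 through steps 5–8 is equally long).

**Steps most likely to fail**

Step 14. Hydrogen delivery to the C2=C3 bond of the unprimed unit may be slow or poorly face-selective, because ring B carries the orthogonal ring D next to the reacting alkene; the 4-oxo/5-benzyloxy chelating motif may also tie up the catalyst, so that reduction stalls at mixed flavone/flavanone stages. The fallback gives up catalyst control and sets out from 17. Conjugate reduction of both vinylogous esters with LiBH(s-Bu)3 in THF at −78 °C, quenched cold with AcOH, would give the tribenzyl biflavanone as a mixture of C2/C2'' stereoisomers F1. Preparative chromatography on a chiral stationary phase would then isolate the (2S,2''S) isomer, which is 18, where the route is rejoined for step 16.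

Step 12. Acyl substitution at the ring B methyl ester may be too slow, since the ester is shielded by ring D and conjugated to a para methoxy group; prolonged heating with base would then let proton exchange and premature fluoride displacement compete. The fallback activates the ring B carboxyl instead and sets out from 11. Saponification with LiOH in THF/MeOH/H2O would give 2-[3-acetyl-4-(benzyloxy)-2-fluoro-6-methoxyphenyl]-3,4-dimethoxybenzoic acid F2. Claisen condensation of its carboxylate–enolate dianion (LiN(SiMe3)2, 4 equiv) with 13 would give the diketone acid F3. 1,1'-Carbonyldiimidazole in THF would convert this into the acyl imidazolide F4, which is added without isolation to the excess lithium enolate of 4 at −78 °C. This delivers 15, where the route is rejoined.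

Step 9. Transmetalation from the doubly ortho-substituted boronate to a hindered arylpalladium bromide may be slow, so that protodeboronation of 10 and hydrodebromination of 5 outrun C–C bond formation. The fallback replaces boron by zinc and sets out from 9. Bromine–magnesium exchange with i-PrMgCl·LiCl in THF at −20 °C would give methyl 2-(chloromagnesio)-3,4-dimethoxybenzoate F5. ZnCl2 would convert it into methyl 2-(chlorozincio)-3,4-dimethoxybenzoate F6. Negishi coupling of F6 with 5 (Pd(OAc)2, RuPhos, THF, 60 °C), a reaction type that tolerates ketones and forms highly hindered biaryls, would give 11, where the route is rejoined.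

**Further compounds**

F1 | step 14 | tribenzyl biflavanone as a mixture of stereoisomers at C2 and C2'' | COc1cc(OCc2ccccc2)c2c(c1)OC(c1ccc(OC)c(OC)c1-c1c(OC)cc(OCc3ccccc3)c3c1OC(c1cc(OC)c(OCc4ccccc4)c(OC)c1)CC3=O)CC2=O
F2 | step 12 | 2-[3-acetyl-4-(benzyloxy)-2-fluoro-6-methoxyphenyl]-3,4-dimethoxybenzoic acid | OC(=O)c1ccc(OC)c(OC)c1-c1c(OC)cc(OCc2ccccc2)c(C(C)=O)c1F
F3 | step 12 | 2-[4-(benzyloxy)-3-{3-[4-(benzyloxy)-3,5-dimethoxyphenyl]-3-oxopropanoyl}-2-fluoro-6-methoxyphenyl]-3,4-dimethoxybenzoic acid | OC(=O)c1ccc(OC)c(OC)c1-c1c(OC)cc(OCc2ccccc2)c(C(=O)CC(=O)c2cc(OC)c(OCc3ccccc3)c(OC)c2)c1F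
F4 | step 12 | acyl imidazolide of F3 | O=C(c1ccc(OC)c(OC)c1-c1c(OC)cc(OCc2ccccc2)c(C(=O)CC(=O)c2cc(OC)c(OCc3ccccc3)c(OC)c2)c1F)n1ccnc1
F5 | step 9 | methyl 2-(chloromagnesio)-3,4-dimethoxybenzoate | COC(=O)c1ccc(OC)c(OC)c1[Mg]Cl
F6 | step 9 | methyl 2-(chlorozincio)-3,4-dimethoxybenzoate | COC(=O)c1ccc(OC)c(OC)c1[Zn]Cl
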